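## Structural features

The target joins two flavonoid units through one methylene carbon: a 4'-O-methylkaempferol (ring A = benzo ring C4a–C8a with 5-OH and 7-OH, ring C = 3-hydroxy-4-pyranone, ring B = 4-methoxyphenyl on C2) and a dihydrochalcone (ring D = acylated phloroglucinol ring, ring E = 4-hydroxyphenyl, joined by a C(=O)CH2CH2 chain). The bridge runs from C8 of ring A to D3 of ring D, which is numbered D1 (acyl), D2 (OH), D3 (CH2 bridge), D4 (OCH3), D5 (CH3), D6 (OH) and is therefore hexasubstituted. There is no stereocentre, no stereogenic axis and no configured alkene, so every selectivity question concerns position, not configuration. Fragile groups are the five free phenols on two very electron-rich rings, the flavonol enol, and ring C, which strong base can open and which, with a free 5-OH, can re-close on the other oxygen (6/8 isomerisation); the two O-methyl groups must survive, so methyl ethers cannot serve as protecting groups. The real difficulty is twofold: six different substituents must be placed on ring D, and an unsymmetrical Ar–CH2–Ar' bond must be made between two phloroglucinol-type nucleophiles at C8 (not C6) without homo-coupling. The key step exploits the fact that D2, D4 and D6 carry oxygen while D1, D3 and D5 carry carbon, which is the alternating pattern of a tetraketide. D4–OCH3 is then the methyl enol ether of the central carbonyl, i.e. C4–OCH3 of a 4-methoxy-2-pyrone; D3 and D5 are pyrone C3 and C5, and D1 is the methylene of a 6-(2-oxoalkyl) side chain. Because D2 and D6 are both OH and flank the acyl group, closing the D1–D2 bond from such a pyrone can give only one ring, and the bridge carbon can be attached beforehand to pyrone C3, the single nucleophilic carbon of a 4-hydroxy-2-pyrone.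

## Logic of the disconnections

19 to 18: the four benzylic C–O bonds (on O3, O5, O7 of the flavonol and on the ring E oxygen) are cut. Benzyl is the only ether here that can be removed without touching the two O-methyl groups, and 5-O-benzyl also blocks 6/8 isomerisation of ring C in all earlier steps. The forward hydrogenolysis must spare the C2=C3 bond, the aryl ketone and the diarylmethane.

18 to 16 (key disconnection, through 17): the ring D carbon–carbon bond D1–D2 is cut and the D2 carbon is reconnected as a lactone to the oxygen on D6. Ring D does not exist until the penultimate step; in one sentence, the route folds a 4-methoxy-2-pyrone, 16, that is already bonded through the future bridge carbon to C8 of the finished flavonol, into ring D by Claisen condensation. The hexasubstituted benzene becomes a pyrone whose substituents are installed one at a time, and the Ar–CH2–Ar' problem becomes an Ar–CH2–C3(pyrone) problem. The forward step must close by C-acylation only, and the flavone must tolerate methoxide.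

16 to 12 + 15: the bond between the methylene on pyrone C6 and the ketone carbonyl is cut. This removes the whole ring E side chain as an acyl donor and leaves a pyrone with two methyl groups. The forward step needs deprotonation at the C6 methyl only and a single acyl transfer.

15 to 13 (through 14): the amide C–N bond is cut, leading back to a catalogue acid. The forward step is a routine activation and aminolysis.

12 to 11: the O–CH3 bond on pyrone C4 is cut. The methyl group is added after the bridge is made because the free 4-OH is what makes C3 nucleophilic. The forward step must alkylate the C4 oxygen and not the C2 oxygen.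

11 to 8 + 9 (through 10): the bond between the bridge carbon and pyrone C3 is cut. In 8 the bridge carbon is the only electrophile; in 9, C3 is the only CH-acidic carbon. Hetero-coupling is therefore fixed by polarity and neither partner can dimerise through a one-carbon unit. The forward step must reduce 10 faster than a second molecule of 9 can add to it.

8 to 7 to 6: the C8–CHO bond is cut (carbon monoxide as the one-carbon source), then the 3-O–benzyl bond. The iodine marks C8 through the flavonol synthesis and is exchanged for the bridge carbon only when no base-sensitive aldehyde has to be carried.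

6 to 4 (through 5) and 4 to 2 + 3: the O1–C2 bond and the C3–O bond of ring C are cut, then the Cα=Cβ bond of the enone. Since 2 has a single free phenol, next to the iodine, ring C can only close there, which fixes the halogen at C8.

2 to 1: the C–I bond is cut. The forward iodination must go ortho to the free hydroxyl and not to the position between the two benzyloxy groups.

## Other disconnections considered

Alternative 1: Cut both aryl–CH2 bonds of the bridge. The forward key step is condensation of kaempferide A1 with formaldehyde and the preformed dihydrochalcone A2, or stepwise through the Mannich base A3 of A2 and its ortho-quinone methide. This is the route drawn first. A1 offers C6 and C8 to the electrophile, both partners also react with themselves to give symmetrical dimers, and A2 still has to be made with its full substitution pattern by selective C-methylation, O-methylation and acylation of a phloroglucinol. The chosen plan fixes C8 through the single phenol of 2, fixes hetero-coupling by polarity, and builds ring D with its substituents already placed.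

Alternative 2: Cut only the C8–CH2 bond. The forward key step is a Suzuki–Miyaura sp2–sp3 coupling of 7 with the benzylic boronate A4 of a fully protected ring D, followed by hydrogenolysis. The site of coupling is secure, but both partners are flanked by two ortho substituents, benzylic boronates of this kind are prone to protodeboronation, and A4 contains the hexasubstituted ring, so the hardest part of the target is moved into a long preparation of A4 and not solved. The chosen plan is shorter overall because ring formation and bridge placement are the same event.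

Alternative 3: Cut ring C last. The forward key step is a Claisen–Schmidt condensation of the diarylmethane acetophenone A5 with 3, followed by Algar–Flynn–Oyamada closure. A5 has two different phenols ortho to its acetyl group, so ring C can close to either the 8- or the 6-benzyl flavonol; the CH2 next to the ring D ketone competes for the aldehyde; and A5 itself again needs a cross-selective methylene coupling of two phloroglucinols. The chosen plan closes ring C when only one phenol is free and no second enolisable ketone is present.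

Key step: step 10

Assumption: compounds 1, 3, 9 and 13 are taken as catalogue compounds (9 is 4-hydroxy-5,6-dimethyl-2H-pyran-2-one).
Remark: the target has no stereogenic element; the only stereo-defined species on the route are the E-alkene of 4, the racemic trans pair 5 and the ring-derived alkene geometry of 17, all of which disappear.

## Route

Step 1
Reactants: 1 1-[2,4-bis(benzyloxy)-6-hydroxyphenyl]ethan-1-one
Product: 2 1-[4,6-bis(benzyloxy)-2-hydroxy-3-iodophenyl]ethan-1-one
Conditions: NIS (1.05 equiv), CF3CO2H (10 mol %), MeCN, 0 °C to rt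
Reagents that add atoms: N-iodosuccinimide, O=C1CCC(=O)N1I
Why: Electrophilic aromatic iodination; of the two free ring positions, the one ortho to the free hydroxyl is the more accessible, because the other lies between two benzyloxy groups whose benzyl arms are turned towards it.

Step 2
Reactants: 2 1-[4,6-bis(benzyloxy)-2-hydroxy-3-iodophenyl]ethan-1-one; 3 4-methoxybenzaldehyde
Product: 4 (2E)-1-[4,6-bis(benzyloxy)-2-hydroxy-3-iodophenyl]-3-(4-methoxyphenyl)prop-2-en-1-one
Conditions: KOH (50% aq.), EtOH, rt
Reagents that add atoms: none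
Why: Claisen–Schmidt condensation of the methyl ketone enolate with a non-enolisable aldehyde; E1cB dehydration gives the conjugated E-enone, and the aryl iodide and benzyl ethers are inert to aqueous alkali.

Step 3
Reactants: 4 (2E)-1-[4,6-bis(benzyloxy)-2-hydroxy-3-iodophenyl]-3-(4-methoxyphenyl)prop-2-en-1-one
Product: 6 5,7-bis(benzyloxy)-3-hydroxy-8-iodo-2-(4-methoxyphenyl)-4H-chromen-4-one, via trans-dihydroflavonol 5 (not isolated)
Conditions: 30% H2O2, NaOH (aq.), MeOH/THF, 0 °C to rt
Reagents that add atoms: hydrogen peroxide, OO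
Why: Algar–Flynn–Oyamada reaction: alkaline peroxide oxidises the enone, the only phenoxide closes ring C to the trans-dihydroflavonol 5, and further peroxide dehydrogenates it to the flavonol; since that phenoxide is next to the iodine, the iodine must end at C8.

Step 4
Reactants: 6 5,7-bis(benzyloxy)-3-hydroxy-8-iodo-2-(4-methoxyphenyl)-4H-chromen-4-one
Product: 7 3,5,7-tris(benzyloxy)-8-iodo-2-(4-methoxyphenyl)-4H-chromen-4-one
Conditions: BnBr, K2CO3, DMF, 50 °C
Reagents that add atoms: benzyl bromide, BrCc1ccccc1
Why: Williamson etherification of the acidic 3-hydroxyl (an enol next to the carbonyl), the only free OH in 6; the ether removes the last acidic proton before the base-mediated steps.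

Step 5
Reactants: 7 3,5,7-tris(benzyloxy)-8-iodo-2-(4-methoxyphenyl)-4H-chromen-4-one
Product: 8 3,5,7-tris(benzyloxy)-2-(4-methoxyphenyl)-4-oxo-4H-chromene-8-carbaldehyde
Conditions: CO (3 bar), Et3SiH, PdCl2(dppp) (5 mol %), Na2CO3, DMF, 80 °C
Reagents that add atoms: carbon monoxide, [C-]#[O+]
Why: Palladium-catalysed reductive carbonylation (formylation) of an aryl iodide: oxidative addition to zerovalent palladium, CO insertion to the acyl complex and hydride transfer from the silane; the chelating diphosphine disfavours direct hydrodeiodination.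

Step 6
Reactants: 8 3,5,7-tris(benzyloxy)-2-(4-methoxyphenyl)-4-oxo-4H-chromene-8-carbaldehyde; 9 4-hydroxy-5,6-dimethyl-2H-pyran-2-one
Product: 11 3-{[3,5,7-tris(benzyloxy)-2-(4-methoxyphenyl)-4-oxo-4H-chromen-8-yl]methyl}-4-hydroxy-5,6-dimethyl-2H-pyran-2-one, via Knoevenagel adduct 10 (not isolated)
Conditions: Hantzsch ester (diethyl 2,6-dimethyl-1,4-dihydropyridine-3,5-dicarboxylate, 1.2 equiv), L-proline (20 mol %), CH2Cl2/EtOH, 40 °C
Reagents that add atoms: none
Why: Three-component reductive alkylation: amine-catalysed Knoevenagel condensation at C3 of the hydroxypyrone (its only CH-acidic carbon) gives the alkylidene dione 10, which the dihydropyridine reduces by conjugate hydride transfer before a second pyrone can add.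

Step 7
Reactants: 11 3-{[3,5,7-tris(benzyloxy)-2-(4-methoxyphenyl)-4-oxo-4H-chromen-8-yl]methyl}-4-hydroxy-5,6-dimethyl-2H-pyran-2-one
Product: 12 3-{[3,5,7-tris(benzyloxy)-2-(4-methoxyphenyl)-4-oxo-4H-chromen-8-yl]methyl}-4-methoxy-5,6-dimethyl-2H-pyran-2-one
Conditions: Me2SO4, K2CO3, acetone, reflux
Reagents that add atoms: dimethyl sulfate, COS(=O)(=O)OC
Why: O-Methylation of the potassium salt of a vinylogous acid with a hard methylating agent, the standard way to 4-methoxy-2-pyrones; every other oxygen of 11 is already etherified.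

Step 8
Reactants: 13 3-[4-(benzyloxy)phenyl]propanoic acid
Product: 15 3-[4-(benzyloxy)phenyl]-N-methoxy-N-methylpropanamide, via acyl imidazole 14 (not isolated)
Conditions: CDI, CH2Cl2, rt; then MeNHOMe·HCl, rt
Reagents that add atoms: N,O-dimethylhydroxylamine hydrochloride, CNOC.Cl; 1,1'-carbonyldiimidazole, O=C(n1ccnc1)n1ccnc1 (supplies the imidazolyl group of 14 only)
Why: Carboxyl activation as the acyl imidazole and aminolysis to the N-methoxy-N-methylamide, an acyl donor that transfers its acyl group only once.

Step 9
Reactants: 12 3-{[3,5,7-tris(benzyloxy)-2-(4-methoxyphenyl)-4-oxo-4H-chromen-8-yl]methyl}-4-methoxy-5,6-dimethyl-2H-pyran-2-one; 15 3-[4-(benzyloxy)phenyl]-N-methoxy-N-methylpropanamide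
Product: 16 6-{4-[4-(benzyloxy)phenyl]-2-oxobutyl}-4-methoxy-5-methyl-3-{[3,5,7-tris(benzyloxy)-2-(4-methoxyphenyl)-4-oxo-4H-chromen-8-yl]methyl}-2H-pyran-2-one
Conditions: LiN(iPr)2 (1.15 equiv), THF, −78 °C; then 15, −78 to −20 °C; 1 M HCl, 0 °C
Reagents that add atoms: none
Why: Vinylogous enolate acylation: only the C6 methyl is conjugated through C5=C6 and C3=C4 to the lactone carbonyl, so it is the site of deprotonation. The chelated tetrahedral lithium adduct of the N-methoxy-N-methylamide releases the ketone only on work-up, which prevents double addition and proton transfer from the acidic product.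

Step 10
Reactants: 16 6-{4-[4-(benzyloxy)phenyl]-2-oxobutyl}-4-methoxy-5-methyl-3-{[3,5,7-tris(benzyloxy)-2-(4-methoxyphenyl)-4-oxo-4H-chromen-8-yl]methyl}-2H-pyran-2-one
Product: 18 3-[4-(benzyloxy)phenyl]-1-[2,6-dihydroxy-4-methoxy-3-methyl-5-{[3,5,7-tris(benzyloxy)-2-(4-methoxyphenyl)-4-oxo-4H-chromen-8-yl]methyl}phenyl]propan-1-one, via ring-opened methyl ester 17 (not isolated)
Conditions: NaOMe (5 equiv), MeOH/THF, 65 °C; then 1 M HCl, 0 °C
Reagents that add atoms: sodium methoxide, C[O-].[Na+] (its methoxy group is carried by 17 only and is expelled again before 18)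
Why: Methoxide opens the lactone at C2 to the (2E)-β-methoxyacrylate 17 (a tetraketide with its central carbonyl masked as the methyl enol ether; the same ester can form by E1cB opening of the side-chain dienolate to an acylketene that methanol traps), and the methylene between the two ketones then attacks the ester carbonyl in a Claisen (Dieckmann-type) condensation, after which loss of methoxide and two enolisations give aromatic ring D. The closest known reaction type is the base-induced recyclisation of 6-(2-oxoalkyl)-4-hydroxy- and 4-methoxy-2-pyrones to acylphloroglucinols, the laboratory counterpart of the biosynthetic chalcone folding. Ring D closes as a six-membered carbocycle by 6-exo-trig C-acylation, and the cis relation of ester and ketone chain across the enol-ether double bond, inherited from the pyrone ring, keeps the two ends within reach. No stereocentre is formed, and the CH(CH3) centre of 17 becomes planar on aromatisation. The selectivity needed is Claisen closure over aldol closure and over return to the pyrone: an aldol would have to use the old pyrone C3, which carries the flavonylmethyl group and could only give a quaternary, non-aromatisable and therefore reversible adduct, whereas the Claisen product is removed irreversibly as the aromatic bis-phenoxide. Regiochemistry cannot go wrong, because the lactone carbon and the former ring-oxygen carbon both end as C–OH next to the acyl group, the enol ether ends para to it as OCH3, and pyrone C3 and C5 deliver the CH2 bridge and the CH3. Methoxide in methanol makes exchange at the vinylogous ester carbon degenerate, and the 5-O-benzyl group ensures that any reversible opening of ring C can only re-close on the original oxygen.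

Step 11
Reactants: 18 3-[4-(benzyloxy)phenyl]-1-[2,6-dihydroxy-4-methoxy-3-methyl-5-{[3,5,7-tris(benzyloxy)-2-(4-methoxyphenyl)-4-oxo-4H-chromen-8-yl]methyl}phenyl]propan-1-one
Product: 19 4'''-hydroxytrianguletin, 8-({2,4-dihydroxy-3-[3-(4-hydroxyphenyl)propanoyl]-6-methoxy-5-methylphenyl}methyl)-3,5,7-trihydroxy-2-(4-methoxyphenyl)-4H-chromen-4-one
Conditions: H2 (1 atm), 10% Pd/C, THF/MeOH, rt
Reagents that add atoms: none
Why: Catalytic hydrogenolysis of four aryl benzyl ethers; the methyl ethers, the diarylmethane, the hydrogen-bonded aryl ketone and the flavonol C2=C3 bond should be inert at ambient pressure and temperature.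

## Compound list

1 | 1-[2,4-bis(benzyloxy)-6-hydroxyphenyl]ethan-1-one | CC(=O)c1c(O)cc(OCc2ccccc2)cc1OCc1ccccc1 | starting material
2 | 1-[4,6-bis(benzyloxy)-2-hydroxy-3-iodophenyl]ethan-1-one | CC(=O)c1c(O)c(I)c(OCc2ccccc2)cc1OCc1ccccc1 | intermediate
3 | 4-methoxybenzaldehyde | COc1ccc(C=O)cc1 | starting material
4 | (2E)-1-[4,6-bis(benzyloxy)-2-hydroxy-3-iodophenyl]-3-(4-methoxyphenyl)prop-2-en-1-one | COc1ccc(/C=C/C(=O)c2c(O)c(I)c(OCc3ccccc3)cc2OCc2ccccc2)cc1 | intermediate
5 | trans-5,7-bis(benzyloxy)-3-hydroxy-8-iodo-2-(4-methoxyphenyl)-2,3-dihydro-4H-chromen-4-one (racemic; the 2R,3R enantiomer is drawn) | COc1ccc([C@H]2Oc3c(I)c(OCc4ccccc4)cc(OCc4ccccc4)c3C(=O)[C@@H]2O)cc1 | intermediate (not isolated)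
6 | 5,7-bis(benzyloxy)-3-hydroxy-8-iodo-2-(4-methoxyphenyl)-4H-chromen-4-one | COc1ccc(-c2oc3c(I)c(OCc4ccccc4)cc(OCc4ccccc4)c3c(=O)c2O)cc1 | intermediate
7 | 3,5,7-tris(benzyloxy)-8-iodo-2-(4-methoxyphenyl)-4H-chromen-4-one | COc1ccc(-c2oc3c(I)c(OCc4ccccc4)cc(OCc4ccccc4)c3c(=O)c2OCc2ccccc2)cc1 | intermediate
8 | 3,5,7-tris(benzyloxy)-2-(4-methoxyphenyl)-4-oxo-4H-chromene-8-carbaldehyde | COc1ccc(-c2oc3c(C=O)c(OCc4ccccc4)cc(OCc4ccccc4)c3c(=O)c2OCc2ccccc2)cc1 | intermediate
9 | 4-hydroxy-5,6-dimethyl-2H-pyran-2-one | Cc1oc(=O)cc(O)c1C | starting material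
10 | 3-{[3,5,7-tris(benzyloxy)-2-(4-methoxyphenyl)-4-oxo-4H-chromen-8-yl]methylidene}-5,6-dimethyl-2H-pyran-2,4(3H)-dione (alkene geometry not defined; both isomers reduce to 11) | CC1=C(C)C(=O)C(=Cc2c(OCc3ccccc3)cc(OCc3ccccc3)c3c(=O)c(OCc4ccccc4)c(-c4ccc(OC)cc4)oc23)C(=O)O1 | intermediate (not isolated)
11 | 3-{[3,5,7-tris(benzyloxy)-2-(4-methoxyphenyl)-4-oxo-4H-chromen-8-yl]methyl}-4-hydroxy-5,6-dimethyl-2H-pyran-2-one | Cc1oc(=O)c(Cc2c(OCc3ccccc3)cc(OCc3ccccc3)c3c(=O)c(OCc4ccccc4)c(-c4ccc(OC)cc4)oc23)c(O)c1C | intermediate
12 | 3-{[3,5,7-tris(benzyloxy)-2-(4-methoxyphenyl)-4-oxo-4H-chromen-8-yl]methyl}-4-methoxy-5,6-dimethyl-2H-pyran-2-one | Cc1oc(=O)c(Cc2c(OCc3ccccc3)cc(OCc3ccccc3)c3c(=O)c(OCc4ccccc4)c(-c4ccc(OC)cc4)oc23)c(OC)c1C | intermediate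
13 | 3-[4-(benzyloxy)phenyl]propanoic acid | OC(=O)CCc1ccc(OCc2ccccc2)cc1 | starting material
14 | 3-[4-(benzyloxy)phenyl]-1-(1H-imidazol-1-yl)propan-1-one | O=C(CCc1ccc(OCc2ccccc2)cc1)n1ccnc1 | intermediate (not isolated)
15 | 3-[4-(benzyloxy)phenyl]-N-methoxy-N-methylpropanamide | CON(C)C(=O)CCc1ccc(OCc2ccccc2)cc1 | intermediate
16 | 6-{4-[4-(benzyloxy)phenyl]-2-oxobutyl}-4-methoxy-5-methyl-3-{[3,5,7-tris(benzyloxy)-2-(4-methoxyphenyl)-4-oxo-4H-chromen-8-yl]methyl}-2H-pyran-2-one | COc1c(C)c(CC(=O)CCc2ccc(OCc3ccccc3)cc2)oc(=O)c1Cc1c(OCc2ccccc2)cc(OCc2ccccc2)c2c(=O)c(OCc3ccccc3)c(-c3ccc(OC)cc3)oc12 | intermediate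
17 | methyl (2E)-9-[4-(benzyloxy)phenyl]-3-methoxy-4-methyl-5,7-dioxo-2-{[3,5,7-tris(benzyloxy)-2-(4-methoxyphenyl)-4-oxo-4H-chromen-8-yl]methyl}non-2-enoate (C4 not configured; drawn as the keto form) | COC(=O)/C(Cc1c(OCc2ccccc2)cc(OCc2ccccc2)c2c(=O)c(OCc3ccccc3)c(-c3ccc(OC)cc3)oc12)=C(/OC)C(C)C(=O)CC(=O)CCc1ccc(OCc2ccccc2)cc1 | intermediate (not isolated)
18 | 3-[4-(benzyloxy)phenyl]-1-[2,6-dihydroxy-4-methoxy-3-methyl-5-{[3,5,7-tris(benzyloxy)-2-(4-methoxyphenyl)-4-oxo-4H-chromen-8-yl]methyl}phenyl]propan-1-one | COc1ccc(-c2oc3c(Cc4c(O)c(C(=O)CCc5ccc(OCc6ccccc6)cc5)c(O)c(C)c4OC)c(OCc4ccccc4)cc(OCc4ccccc4)c3c(=O)c2OCc2ccccc2)cc1 | intermediate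
19 | 4'''-hydroxytrianguletin | COc1ccc(-c2oc3c(Cc4c(O)c(C(=O)CCc5ccc(O)cc5)c(O)c(C)c4OC)c(O)cc(O)c3c(=O)c2O)cc1 | target

## Step count and least certain steps

Total steps: 11. Longest linear sequence: 10 (steps 1 to 7, then 9, 10 and 11; step 8 is a one-step branch).

Step 10 (key step). The pyrone may fail to open, because deprotonation of the side chain turns it into an electron-rich dienolate, or the opened chain may return to the pyrone faster than it undergoes C-acylation at the hindered, fully substituted ester. Long heating with methoxide then risks opening of ring C of the flavone. The fallback forms the bridge on a preformed ring D; it sets out from 8 and comes back at 18. Aldehyde 8 is reduced (NaBH4, THF/MeOH, −20 °C) to 3,5,7-tris(benzyloxy)-8-(hydroxymethyl)-2-(4-methoxyphenyl)-4H-chromen-4-one F1. Separately, catalogue 1-(2,4,6-trihydroxy-3-methylphenyl)ethan-1-one is mono-methylated at the oxygen para to the acetyl group (Me2SO4, 1 equiv, K2CO3, acetone) to 1-(2,6-dihydroxy-4-methoxy-3-methylphenyl)ethan-1-one F2. F2 is condensed with 4-(benzyloxy)benzaldehyde (KOH, EtOH) to (2E)-3-[4-(benzyloxy)phenyl]-1-(2,6-dihydroxy-4-methoxy-3-methylphenyl)prop-2-en-1-one F3, which is hydrogenated at the alkene only (H2, RhCl(PPh3)3, toluene/EtOH) to 3-[4-(benzyloxy)phenyl]-1-(2,6-dihydroxy-4-methoxy-3-methylphenyl)propan-1-one F4. Acid-catalysed Friedel–Crafts benzylation (Sc(OTf)3 cat., CH2Cl2, 0 °C, F4 in excess) of the single free ring position of F4 by the cation from F1 should give 18.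

Step 3. With an alkoxy group ortho to the carbonyl (the future 5-O-benzyl), the oxidative cyclisation can close through the α-carbon to a five-membered aurone instead of the flavonol. The fallback sets out from 4 and comes back at 6. Iodine-catalysed oxidative cyclisation (I2 cat., DMSO, 110 °C) gives 5,7-bis(benzyloxy)-8-iodo-2-(4-methoxyphenyl)-4H-chromen-4-one F5. Deprotonation at C3 (LiN(iPr)2, THF, −78 °C) and trapping with B(OMe)3 gives dimethyl [5,7-bis(benzyloxy)-8-iodo-2-(4-methoxyphenyl)-4-oxo-4H-chromen-3-yl]boronate F6, which is not isolated; oxidation (H2O2, AcOH) should give 6.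

Step 5. Hydride transfer to the aryl–palladium intermediate may outrun CO insertion at the hindered C8, which means loss of iodine without formylation; a ligand-free palladium/silane combination could also start to cleave benzyl ethers. The fallback sets out from 7 and comes back at 8. Suzuki–Miyaura coupling with KBF3(CH=CH2) (PdCl2(dppf), Cs2CO3, THF/H2O, 80 °C) gives 3,5,7-tris(benzyloxy)-8-ethenyl-2-(4-methoxyphenyl)-4H-chromen-4-one F7, and Lemieux–Johnson cleavage (OsO4 cat., NaIO4, 2,6-lutidine, dioxane/H2O) should give 8.

Step 7. Methylation may occur in part on the C2 oxygen, giving the 2-methoxy-4-pyranone; this is a known tendency of 3,5-dialkyl-4-hydroxy-2-pyrones, and that isomer would fold to a ring D without the O-methyl group. The fallback reverses the polarity; it sets out from 11 and comes back at 12. Sulfonylation (TsCl, Et3N, CH2Cl2, 0 °C) gives 3-{[3,5,7-tris(benzyloxy)-2-(4-methoxyphenyl)-4-oxo-4H-chromen-8-yl]methyl}-5,6-dimethyl-2-oxo-2H-pyran-4-yl 4-methylbenzenesulfonate F8, and addition–elimination of methoxide at C4 (NaOMe, MeOH, 0 °C to rt) should give 12 with the lactone carbonyl untouched.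

Step 9. The lithiated pyrone may add to the chromone carbonyl of another molecule, or deprotonation may be incomplete at the hindered, poorly soluble substrate. The fallback makes the side chain before the flavone is present; it sets out from 9 (with 15 and 8) and comes back at 16. The dianion of 9 (LiN(iPr)2, 2.2 equiv, THF, −78 °C) is acylated with 15 to give 6-{4-[4-(benzyloxy)phenyl]-2-oxobutyl}-4-hydroxy-5-methyl-2H-pyran-2-one F9. Reductive alkylation of F9 at C3 with 8 (Hantzsch ester, L-proline) gives 6-{4-[4-(benzyloxy)phenyl]-2-oxobutyl}-4-hydroxy-5-methyl-3-{[3,5,7-tris(benzyloxy)-2-(4-methoxyphenyl)-4-oxo-4H-chromen-8-yl]methyl}-2H-pyran-2-one F10. Methylation of its most acidic hydroxyl (Me2SO4, 1.05 equiv, K2CO3, 1.0 equiv, acetone) should give 16.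

## Further compounds

F1 | step 10 | 3,5,7-tris(benzyloxy)-8-(hydroxymethyl)-2-(4-methoxyphenyl)-4H-chromen-4-one | COc1ccc(-c2oc3c(CO)c(OCc4ccccc4)cc(OCc4ccccc4)c3c(=O)c2OCc2ccccc2)cc1
F2 | step 10 | 1-(2,6-dihydroxy-4-methoxy-3-methylphenyl)ethan-1-one | COc1cc(O)c(C(C)=O)c(O)c1C
F3 | step 10 | (2E)-3-[4-(benzyloxy)phenyl]-1-(2,6-dihydroxy-4-methoxy-3-methylphenyl)prop-2-en-1-one | COc1cc(O)c(C(=O)/C=C/c2ccc(OCc3ccccc3)cc2)c(O)c1C
F4 | step 10 | 3-[4-(benzyloxy)phenyl]-1-(2,6-dihydroxy-4-methoxy-3-methylphenyl)propan-1-one | COc1cc(O)c(C(=O)CCc2ccc(OCc3ccccc3)cc2)c(O)c1C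
F5 | step 3 | 5,7-bis(benzyloxy)-8-iodo-2-(4-methoxyphenyl)-4H-chromen-4-one | COc1ccc(-c2cc(=O)c3c(OCc4ccccc4)cc(OCc4ccccc4)c(I)c3o2)cc1
F6 | step 3 | dimethyl [5,7-bis(benzyloxy)-8-iodo-2-(4-methoxyphenyl)-4-oxo-4H-chromen-3-yl]boronate | COc1ccc(-c2oc3c(I)c(OCc4ccccc4)cc(OCc4ccccc4)c3c(=O)c2B(OC)OC)cc1
F7 | step 5 | 3,5,7-tris(benzyloxy)-8-ethenyl-2-(4-methoxyphenyl)-4H-chromen-4-one | COc1ccc(-c2oc3c(C=C)c(OCc4ccccc4)cc(OCc4ccccc4)c3c(=O)c2OCc2ccccc2)cc1
F8 | step 7 | 3-{[3,5,7-tris(benzyloxy)-2-(4-methoxyphenyl)-4-oxo-4H-chromen-8-yl]methyl}-5,6-dimethyl-2-oxo-2H-pyran-4-yl 4-methylbenzenesulfonate | Cc1ccc(S(=O)(=O)Oc2c(C)c(C)oc(=O)c2Cc2c(OCc3ccccc3)cc(OCc3ccccc3)c3c(=O)c(OCc4ccccc4)c(-c4ccc(OC)cc4)oc23)cc1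
F9 | step 9 | 6-{4-[4-(benzyloxy)phenyl]-2-oxobutyl}-4-hydroxy-5-methyl-2H-pyran-2-one | Cc1c(O)cc(=O)oc1CC(=O)CCc1ccc(OCc2ccccc2)cc1
F10 | step 9 | 6-{4-[4-(benzyloxy)phenyl]-2-oxobutyl}-4-hydroxy-5-methyl-3-{[3,5,7-tris(benzyloxy)-2-(4-methoxyphenyl)-4-oxo-4H-chromen-8-yl]methyl}-2H-pyran-2-one | Cc1c(O)c(Cc2c(OCc3ccccc3)cc(OCc3ccccc3)c3c(=O)c(OCc4ccccc4)c(-c4ccc(OC)cc4)oc23)c(=O)oc1CC(=O)CCc1ccc(OCc2ccccc2)cc1
A1 | alternative 1 | kaempferide, 3,5,7-trihydroxy-2-(4-methoxyphenyl)-4H-chromen-4-one | COc1ccc(-c2oc3cc(O)cc(O)c3c(=O)c2O)cc1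
A2 | alternative 1 | 1-(2,6-dihydroxy-4-methoxy-3-methylphenyl)-3-(4-hydroxyphenyl)propan-1-one | COc1cc(O)c(C(=O)CCc2ccc(O)cc2)c(O)c1C
A3 | alternative 1 | 1-{3-[(dimethylamino)methyl]-2,6-dihydroxy-4-methoxy-5-methylphenyl}-3-(4-hydroxyphenyl)propan-1-one | COc1c(C)c(O)c(C(=O)CCc2ccc(O)cc2)c(O)c1CN(C)C
A4 | alternative 2 | 1-{2,6-bis(benzyloxy)-4-methoxy-3-methyl-5-[(4,4,5,5-tetramethyl-1,3,2-dioxaborolan-2-yl)methyl]phenyl}-3-[4-(benzyloxy)phenyl]propan-1-one | COc1c(C)c(OCc2ccccc2)c(C(=O)CCc2ccc(OCc3ccccc3)cc2)c(OCc2ccccc2)c1CB1OC(C)(C)C(C)(C)O1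
A5 | alternative 3 | 1-{3-[(3-acetyl-2,4,6-trihydroxyphenyl)methyl]-2,6-dihydroxy-4-methoxy-5-methylphenyl}-3-(4-hydroxyphenyl)propan-1-one | COc1c(C)c(O)c(C(=O)CCc2ccc(O)cc2)c(O)c1Cc1c(O)cc(O)c(C(C)=O)c1O
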